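The route rests on cutting the C2–C3 bond of the pyranone ring (ring C). C2 carries O1 and the phenyl ring B, so in an achiral ortho-benzyloxyaryl diazomethyl ketone it is a doubly activated OCH2Ph carbon whose two enantiotopic hydrogens lie 1,6 to a carbenoid at C3, with only O1 at the 1,5 position. A chiral dirhodium tetracarboxylate turns the diazo carbon into that carbenoid, which inserts into one benzylic C–H bond and so closes ring C, forms C2–C3 and sets the (2S) centre in one operation. The precursor is a fully substituted ring A: diazoacetyl at C4a, benzyloxy at C8a, silyloxy groups at C5 and C7, prenyl groups at C6 and C8.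

Key step: step 5

Remarks on the chemistry
- Flavanone numbering is used throughout (O1, C2, C3, C4, C4a, C5 to C8, C8a). Ring A is the benzo ring, ring B the 2-phenyl ring, ring C the pyranone. "Prenyl" means 3-methylbut-2-en-1-yl and TBS means tert-butyldimethylsilyl.
- The Rh2(PTTL)4 enantiomer that delivers the (2S) product is chosen by trial. The sense of induction of this acceptor-only carbenoid cannot be predicted with confidence; it is to be established on the first cyclisation.
- Precursor design: both silyl ethers go on in one step, because the last ortho hydroxyl stays locked in its hydrogen bond to the ketone. The benzyl group is then put on that hydroxyl under neutral Mitsunobu conditions, so no aryl silyl ether meets a phenoxide or carbonate. O5 must carry a silyl group and not an alkyl group: an alkyl group would place a second set of C–H bonds 1,6 to the carbenoid.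

Step 1
Reactants: 1 2,4,6-trihydroxyacetophenone; 2 prenyl bromide
Product: 3 1-[2,4,6-trihydroxy-3,5-bis(3-methylbut-2-en-1-yl)phenyl]ethan-1-one
Conditions: 2 (2.1 equiv), 10% aq KOH, 0 °C to rt
Reagents that add atoms: prenyl bromide, CC(C)=CCBr
Why: Phenoxide C-alkylation of an acylphloroglucinol: in water the oxygens are hydrogen-bonded, so the allylic bromide should be attacked by the two free ring carbons, which are the only nucleophilic ring positions left.

Step 2
Reactants: 3
Product: 4 1-[2,4-bis(tert-butyldimethylsilyloxy)-6-hydroxy-3,5-bis(3-methylbut-2-en-1-yl)phenyl]ethan-1-one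
Conditions: TBSCl (2.3 equiv), imidazole, DMF, 0 °C to rt
Reagents that add atoms: tert-butyldimethylsilyl chloride, CC(C)(C)[Si](C)(C)Cl
Why: Silyl ether formation: the unchelated para hydroxyl and one of the two equivalent ortho hydroxyls should react, while the last ortho hydroxyl is hydrogen-bonded to the ketone and flanked by prenyl and acetyl, so silylation should stop at the bis-silyl ether.

Step 3
Reactants: 4; 5 benzyl alcohol
Product: 6 1-[2-(benzyloxy)-4,6-bis(tert-butyldimethylsilyloxy)-3,5-bis(3-methylbut-2-en-1-yl)phenyl]ethan-1-one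
Conditions: BnOH, PPh3, diisopropyl azodicarboxylate (DIAD), THF, 0 °C to rt
Reagents that add atoms: benzyl alcohol, OCc1ccccc1
Why: Mitsunobu etherification of a chelated ortho-hydroxyaryl ketone: the phenol is acidic enough to protonate the betaine and then attacks the primary benzylic carbon of the alkoxyphosphonium ion under neutral conditions, which spares the aryl silyl ethers.

Step 4
Reactants: 6
Product: 8 1-[2-(benzyloxy)-4,6-bis(tert-butyldimethylsilyloxy)-3,5-bis(3-methylbut-2-en-1-yl)phenyl]-2-diazoethan-1-one, via trifluoroacetyl diketone 7 (not isolated)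
Conditions: first LiN(SiMe3)2, THF, −78 °C, CF3CO2CH2CF3, cold dilute aq HCl quench; then 4-AcNHC6H4SO2N3, Et3N, H2O (1 equiv), MeCN, rt
Reagents that add atoms: 2,2,2-trifluoroethyl trifluoroacetate, O=C(OCC(F)(F)F)C(F)(F)F (trifluoroacetyl group of 7 only); 4-acetamidobenzenesulfonyl azide, CC(=O)Nc1ccc(cc1)S(=O)(=O)N=[N+]=[N-] (the N2 unit of 8)
Why: Danheiser detrifluoroacetylative diazo transfer: the kinetic lithium enolate of the hindered methyl ketone undergoes Claisen trifluoroacetylation, and the activated diketone then takes the diazo group from the sulfonyl azide (Regitz transfer) while the trifluoroacetyl group leaves on the sulfonamide nitrogen; benzyl ether, silyl ethers and alkenes are not touched.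

Step 5
Reactants: 8
Product: 9 (2S)-5,7-bis(tert-butyldimethylsilyloxy)-6,8-bis(3-methylbut-2-en-1-yl)-2-phenylchroman-4-one
Conditions: dirhodium tetrakis(N-phthaloyl-tert-leucinate), Rh2(PTTL)4 (2 mol %; the antipode that gives the (2S) product), toluene, 0 °C, slow addition of 8 at high dilution
Reagents that add atoms: none
Why: The diazo carbon C3 attacks the dirhodium tetracarboxylate and loses dinitrogen to give an electrophilic rhodium carbenoid, which inserts into one C–H bond of the OCH2Ph carbon (the future C2) through a concerted, asynchronous three-centre transition state with hydride-transfer character, the positive charge building at C2 being stabilised by the O1 lone pair and by ring B. The closest known reaction type is the chiral dirhodium carboxylate-catalysed intramolecular C–H insertion of ortho-alkoxyaryl alpha-diazoketones that gives chroman-4-ones. Ring C is closed in the 1,6-insertion mode, the new C2–C3 bond completing the six-membered ring C3–C4–C4a–C8a–O1–C2. The C2 stereocentre arises from an achiral substrate and is controlled only by the chiral carboxylate ligand wall, which should let the carbenoid reach just one of the two enantiotopic benzylic hydrogens, the catalyst antipode fixing the (2S) sense. The step needs insertion to win over attack on O1 (five-membered oxonium ylide, then 1,2-benzyl shift to a 2-benzylbenzofuran-3-one), attack on O5 and reaction with the alkenes: ylide formation at the doubly flanked aryl ether O1 should be reversible and its 1,2-shift slow while the C–H bond is activated by both oxygen and phenyl, O5 carries a bulky silyl group with silicon and no C–H carbon at the 1,6 position, and both prenyl groups sit meta to C4, so intramolecular cyclopropanation or allylic insertion would need a meta-bridged ring and only the intermolecular reaction, suppressed by slow addition, remains.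

Step 6
Reactants: 9
Product: 10 (2S)-5,7-dihydroxy-6,8-bis(3-methylbut-2-en-1-yl)-2-phenylchroman-4-one
Conditions: Bu4NF (2.5 equiv), AcOH (3 equiv), THF, 0 °C
Reagents that add atoms: none
Why: Fluoride-mediated cleavage of both aryl silyl ethers; the acetic acid buffer should prevent the base-induced E1cB opening of ring C to the chalcone, which is how flavanones racemise at C2, and the prenyl groups are inert.

Compound list
1 | 2,4,6-trihydroxyacetophenone | CC(=O)c1c(O)cc(O)cc1O | starting material
2 | prenyl bromide (1-bromo-3-methylbut-2-ene) | CC(C)=CCBr | starting material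
3 | 1-[2,4,6-trihydroxy-3,5-bis(3-methylbut-2-en-1-yl)phenyl]ethan-1-one | CC(=O)c1c(O)c(CC=C(C)C)c(O)c(CC=C(C)C)c1O | intermediate
4 | 1-[2,4-bis(tert-butyldimethylsilyloxy)-6-hydroxy-3,5-bis(3-methylbut-2-en-1-yl)phenyl]ethan-1-one | CC(=O)c1c(O)c(CC=C(C)C)c(O[Si](C)(C)C(C)(C)C)c(CC=C(C)C)c1O[Si](C)(C)C(C)(C)C | intermediate
5 | benzyl alcohol | OCc1ccccc1 | starting material
6 | 1-[2-(benzyloxy)-4,6-bis(tert-butyldimethylsilyloxy)-3,5-bis(3-methylbut-2-en-1-yl)phenyl]ethan-1-one | CC(=O)c1c(OCc2ccccc2)c(CC=C(C)C)c(O[Si](C)(C)C(C)(C)C)c(CC=C(C)C)c1O[Si](C)(C)C(C)(C)C | intermediate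
7 | 1-[2-(benzyloxy)-4,6-bis(tert-butyldimethylsilyloxy)-3,5-bis(3-methylbut-2-en-1-yl)phenyl]-4,4,4-trifluorobutane-1,3-dione (largely enolised; not isolated) | O=C(CC(=O)C(F)(F)F)c1c(OCc2ccccc2)c(CC=C(C)C)c(O[Si](C)(C)C(C)(C)C)c(CC=C(C)C)c1O[Si](C)(C)C(C)(C)C | intermediate
8 | 1-[2-(benzyloxy)-4,6-bis(tert-butyldimethylsilyloxy)-3,5-bis(3-methylbut-2-en-1-yl)phenyl]-2-diazoethan-1-one | [N-]=[N+]=CC(=O)c1c(OCc2ccccc2)c(CC=C(C)C)c(O[Si](C)(C)C(C)(C)C)c(CC=C(C)C)c1O[Si](C)(C)C(C)(C)C | intermediate
9 | (2S)-5,7-bis(tert-butyldimethylsilyloxy)-6,8-bis(3-methylbut-2-en-1-yl)-2-phenylchroman-4-one | CC(C)=CCc1c(O[Si](C)(C)C(C)(C)C)c(CC=C(C)C)c2c(c1O[Si](C)(C)C(C)(C)C)C(=O)C[C@@H](c1ccccc1)O2 | intermediate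
10 | (2S)-5,7-dihydroxy-6,8-bis(3-methylbut-2-en-1-yl)-2-phenylchroman-4-one | CC(C)=CCc1c(O)c(CC=C(C)C)c2c(c1O)C(=O)C[C@@H](c1ccccc1)O2 | target

Total step count: 6 steps.
Longest linear sequence: 6 steps (1 to 3 to 4 to 6 to 8 to 9 to 10).

Steps most likely to fail

Step 5. The carbenoid may be diverted to the oxonium ylide at O1 with benzyl shift, or the catalyst may discriminate the two enantiotopic benzylic hydrogens poorly. The fallback closes ring C through the O1–C2 bond instead and takes the stereocentre by resolution. It sets out from 3. Protection with methoxymethyl chloride and diisopropylethylamine in CH2Cl2 should give 1-[2-hydroxy-4,6-bis(methoxymethoxy)-3,5-bis(3-methylbut-2-en-1-yl)phenyl]ethan-1-one F1. Claisen–Schmidt condensation with benzaldehyde (KOH, EtOH/H2O, rt) should give (E)-1-[2-hydroxy-4,6-bis(methoxymethoxy)-3,5-bis(3-methylbut-2-en-1-yl)phenyl]-3-phenylprop-2-en-1-one F2. Dilute HCl in MeOH at 40 to 50 °C removes the acetals to give (E)-1-[2,4,6-trihydroxy-3,5-bis(3-methylbut-2-en-1-yl)phenyl]-3-phenylprop-2-en-1-one F3. Intramolecular oxa-Michael addition (NaOAc, EtOH, reflux) closes it to racemic 5,7-dihydroxy-6,8-bis(3-methylbut-2-en-1-yl)-2-phenylchroman-4-one F4. Preparative HPLC on a polysaccharide chiral phase separates the enantiomers and comes back to the route at 10; (2R)-5,7-dihydroxy-6,8-bis(3-methylbut-2-en-1-yl)-2-phenylchroman-4-one F5 is returned to F4 by base-induced ring opening and reclosure.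

Step 1. Over-alkylation at carbon (geminal diprenylation with loss of aromaticity) and O-alkylation may leave the wanted product as a minor part of a mixture. The fallback brings the two side chains in as allyl groups by sigmatropic rearrangement and converts them afterwards. It sets out from 1. O-Allylation with allyl bromide (K2CO3, acetone, reflux) should give 1-[2,4-bis(allyloxy)-6-hydroxyphenyl]ethan-1-one F6. Heating in N,N-diethylaniline at about 200 °C moves both allyl groups to carbon by aromatic Claisen rearrangement; the allyl on the ortho oxygen reaches the adjacent free carbon directly, or the other one by Claisen–Cope if the first is taken, so both orders converge on 1-(3,5-diallyl-2,4,6-trihydroxyphenyl)ethan-1-one F7. Cross-metathesis with excess 2-methylbut-2-ene and second-generation Grubbs catalyst in CH2Cl2 at 40 °C turns both allyl groups into prenyl groups and comes back to the route at 3.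

Step 3. Etherification of a chelated phenol flanked on both sides may be slow or incomplete. The fallback changes the order of protection so that the benzyl group goes on while one ortho hydroxyl is still unchelated. It sets out from 3. Silylation with one equivalent of TBSCl (imidazole, DMF, −20 °C) should give 1-[4-(tert-butyldimethylsilyloxy)-2,6-dihydroxy-3,5-bis(3-methylbut-2-en-1-yl)phenyl]ethan-1-one F8. Mitsunobu mono-benzylation (BnOH, PPh3, DIAD, THF) of the free ortho hydroxyl should give 1-[2-(benzyloxy)-4-(tert-butyldimethylsilyloxy)-6-hydroxy-3,5-bis(3-methylbut-2-en-1-yl)phenyl]ethan-1-one F9. The remaining chelated hydroxyl is then capped with the more reactive TBSOTf and 2,6-lutidine (CH2Cl2, −78 to 0 °C), which comes back to the route at 6.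

Further compounds
F1 | step 5 | 1-[2-hydroxy-4,6-bis(methoxymethoxy)-3,5-bis(3-methylbut-2-en-1-yl)phenyl]ethan-1-one | CC(=O)c1c(O)c(CC=C(C)C)c(OCOC)c(CC=C(C)C)c1OCOC
F2 | step 5 | (E)-1-[2-hydroxy-4,6-bis(methoxymethoxy)-3,5-bis(3-methylbut-2-en-1-yl)phenyl]-3-phenylprop-2-en-1-one | O=C(/C=C/c1ccccc1)c1c(O)c(CC=C(C)C)c(OCOC)c(CC=C(C)C)c1OCOC
F3 | step 5 | (E)-1-[2,4,6-trihydroxy-3,5-bis(3-methylbut-2-en-1-yl)phenyl]-3-phenylprop-2-en-1-one | O=C(/C=C/c1ccccc1)c1c(O)c(CC=C(C)C)c(O)c(CC=C(C)C)c1O
F4 | step 5 | racemic 5,7-dihydroxy-6,8-bis(3-methylbut-2-en-1-yl)-2-phenylchroman-4-one | CC(C)=CCc1c(O)c(CC=C(C)C)c2c(c1O)C(=O)CC(c1ccccc1)O2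
F5 | step 5 | (2R)-5,7-dihydroxy-6,8-bis(3-methylbut-2-en-1-yl)-2-phenylchroman-4-one | CC(C)=CCc1c(O)c(CC=C(C)C)c2c(c1O)C(=O)C[C@H](c1ccccc1)O2
F6 | step 1 | 1-[2,4-bis(allyloxy)-6-hydroxyphenyl]ethan-1-one | CC(=O)c1c(O)cc(OCC=C)cc1OCC=C
F7 | step 1 | 1-(3,5-diallyl-2,4,6-trihydroxyphenyl)ethan-1-one | CC(=O)c1c(O)c(CC=C)c(O)c(CC=C)c1O
F8 | step 3 | 1-[4-(tert-butyldimethylsilyloxy)-2,6-dihydroxy-3,5-bis(3-methylbut-2-en-1-yl)phenyl]ethan-1-one | CC(=O)c1c(O)c(CC=C(C)C)c(O[Si](C)(C)C(C)(C)C)c(CC=C(C)C)c1O
F9 | step 3 | 1-[2-(benzyloxy)-4-(tert-butyldimethylsilyloxy)-6-hydroxy-3,5-bis(3-methylbut-2-en-1-yl)phenyl]ethan-1-one | CC(=O)c1c(OCc2ccccc2)c(CC=C(C)C)c(O[Si](C)(C)C(C)(C)C)c(CC=C(C)C)c1O
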